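## Retrosynthetic overview

1. C8–O: the angelate is put on last, by mixed-anhydride acylation of the C8 hydroxyl of the C8/C10 diol.
2. Ten-membered ring: C3–C4, by intramolecular nickel-catalysed reductive coupling of a (Z)-alkenyl iodide with an α,β-epoxy thioester; the epoxy enone appears directly.
3. cis-α-Methylene-γ-lactone: C6–C7 and O–C12, by indium Barbier allylation of (Z)-3-iodobut-2-enal with a Morita–Baylis–Hillman-derived (Z)-2-(bromomethyl)enoate; the C8 centre controls C7 and C6.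
4. C9–C10: nickel-catalysed acyl–alkyl coupling of a glycidol-derived iodide (C7–C9) with a Sharpless-derived cis-epoxy acid (C10, C1–C3); the C10 carbinol by chelation-controlled MeMgBr addition.
5. Ring order: oxirane, then γ-lactone, then the ten-membered carbocycle; three building blocks (C4–C6, C7–C9, C10–C3) are made in parallel.

Assumption: locants C1–C15 follow germacrane numbering of the target (C1–C2 oxirane, C3 ketone, C4=C5 with C15 methyl, C6 lactone carbinol, C7, C8 ester carbinol, C9, C10 carbinol with C14 methyl, C11=C13, C12 lactone carbonyl); the target is read as (1S,2R,6S,7R,8R,10R), 4Z, with a (Z)-2-methylbut-2-enoate (angelate) ester. PMB = 4-methoxybenzyl, TBS = tert-butyldimethylsilyl, TES = triethylsilyl.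

## Route

Step 1
Reactants: 1 ethyl but-2-ynoate
Product: 2 ethyl (Z)-3-iodobut-2-enoate
Conditions: NaI, AcOH, 110 °C
Reagents that add atoms: sodium iodide, [Na+].[I-]
Why: Anti hydroiodination of the ynoate (conjugate addition of iodide, then protonation) gives the (Z)-β-iodo enoate, placing iodine cis to the carbon that becomes C6.

Step 2
Reactants: 2 ethyl (Z)-3-iodobut-2-enoate
Product: 3 (Z)-3-iodobut-2-en-1-ol
Conditions: iBu2AlH, CH2Cl2, −78 to 0 °C
Reagents that add atoms: none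
Why: 1,2-Reduction of the ester by the aluminium hydride leaves the alkenyl iodide and its geometry untouched.

Step 3
Reactants: 3 (Z)-3-iodobut-2-en-1-ol
Product: 4 (Z)-3-iodobut-2-enal
Conditions: activated MnO2, CH2Cl2, rt
Reagents that add atoms: none
Why: Allylic alcohol oxidation on MnO2 stops at the enal without Z/E isomerisation; the volatile aldehyde is used as a solution.

Step 4
Reactants: 5 (Z)-but-2-ene-1,4-diol
Product: 6 (Z)-4-[(4-methoxybenzyl)oxy]but-2-en-1-ol
Conditions: NaH (1 equiv), 4-methoxybenzyl chloride, Bu4NI (cat.), THF/DMF, 0 °C to rt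
Reagents that add atoms: 4-methoxybenzyl chloride, COc1ccc(CCl)cc1
Why: Williamson etherification of the monoalkoxide of the symmetric diol (diol in excess) gives the mono-PMB ether and leaves one allylic hydroxyl for the directed epoxidation.

Step 5
Reactants: 6 (Z)-4-[(4-methoxybenzyl)oxy]but-2-en-1-ol
Product: 7 [(2R,3S)-3-{[(4-methoxybenzyl)oxy]methyl}oxiran-2-yl]methanol
Conditions: Ti(OiPr)4, (−)-diethyl D-tartrate, tBuOOH, 4 Å molecular sieves, CH2Cl2, −20 °C
Reagents that add atoms: tert-butyl hydroperoxide, CC(C)(C)OO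
Why: Sharpless asymmetric epoxidation, in which the (−)-tartrate–titanium complex delivers oxygen to one enantioface of the (Z)-allylic alcohol, sets both oxirane centres (C1 and C2), and the alkene geometry guarantees the cis-oxirane.

Step 6
Reactants: 7 cis-epoxy alcohol
Product: 8 (2S,3S)-3-{[(4-methoxybenzyl)oxy]methyl}oxirane-2-carboxylic acid
Conditions: TEMPO (cat.), PhI(OAc)2, MeCN/pH 7 buffer, rt
Reagents that add atoms: water, O
Why: Oxoammonium (TEMPO) oxidation of the primary alcohol through the aldehyde hydrate gives the glycidic acid under near-neutral conditions that spare the oxirane and the PMB ether.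

Step 7
Reactants: 9 (S)-oxiran-2-ylmethanol [(S)-glycidol]
Product: 10 (S)-3-iodopropane-1,2-diol
Conditions: LiI, AcOH, THF, 0 °C to rt
Reagents that add atoms: lithium iodide, [Li+].[I-]
Why: SN2 opening of the oxirane by iodide at the unsubstituted carbon gives the iodohydrin and leaves the stereocentre (later C8) untouched.

Step 8
Reactants: 10 (S)-3-iodopropane-1,2-diol
Product: 11 (S)-1-iodo-3-(triethylsilyloxy)propan-2-ol
Conditions: Et3SiCl (1.05 equiv), imidazole, CH2Cl2, −40 °C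
Reagents that add atoms: chlorotriethylsilane, CC[Si](CC)(CC)Cl
Why: Silylation at low temperature discriminates the primary from the secondary hydroxyl, and the primary triethylsilyl ether is the group that step 12 oxidises directly.

Step 9
Reactants: 11 (S)-1-iodo-3-(triethylsilyloxy)propan-2-ol
Product: 12 (S)-2-(tert-butyldimethylsilyloxy)-1-iodo-3-(triethylsilyloxy)propane
Conditions: tBuMe2SiOTf, 2,6-lutidine, CH2Cl2, −78 °C
Reagents that add atoms: tert-butyldimethylsilyl trifluoromethanesulfonate, CC(C)(C)[Si](C)(C)OS(=O)(=O)C(F)(F)F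
Why: Silyl triflate silylation of the secondary alcohol under non-nucleophilic conditions avoids oxirane re-closure and puts a non-chelating group on the C8 oxygen.

Step 10
Reactants: 8 cis-epoxy acid; 12 iodide
Product: 14 (R)-3-(tert-butyldimethylsilyloxy)-1-[(2S,3S)-3-{[(4-methoxybenzyl)oxy]methyl}oxiran-2-yl]-4-(triethylsilyloxy)butan-1-one, via S-pyridin-2-yl thioester 13 (not isolated)
Conditions: 2,2'-dipyridyl disulfide, PPh3, THF, rt; then 12, NiCl2(MeOCH2CH2OMe) (10 mol %), 4,4'-di-tert-butyl-2,2'-bipyridine (11 mol %), Mn powder, DMA, 0 °C to rt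
Reagents that add atoms: none
Why: Nickel-catalysed reductive acyl–alkyl cross-electrophile coupling, in which the primary alkyl radical from 12 is captured by the acylnickel species formed from the 2-pyridyl thioester, gives the C9–C10 ketone without touching the oxirane or either stereocentre.

Step 11
Reactants: 14 epoxy ketone
Product: 16 (2R,4R)-4-(tert-butyldimethylsilyloxy)-2-[(2S,3S)-3-{[(4-methoxybenzyl)oxy]methyl}oxiran-2-yl]-2,5-bis(triethylsilyloxy)pentane, via bromomagnesium alkoxide 15 (not isolated)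
Conditions: MeMgBr, Et2O/CH2Cl2, −78 °C; then Et3SiOTf, 2,6-lutidine, −78 to 0 °C
Reagents that add atoms: methylmagnesium bromide, C[Mg]Br; triethylsilyl trifluoromethanesulfonate, CC[Si](CC)(CC)OS(=O)(=O)C(F)(F)F
Why: Chelation-controlled Grignard addition (Cram chelate between the ketone and oxirane oxygens, methyl attacking the face anti to the C1–C2 bond, the silylated C8 oxygen not competing) sets the C10 carbinol as R, and the alkoxide is silylated in the same flask.

Step 12
Reactants: 16 tris-silyl ether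
Product: 17 (2R,4R)-2-(tert-butyldimethylsilyloxy)-4-[(2S,3S)-3-{[(4-methoxybenzyl)oxy]methyl}oxiran-2-yl]-4-(triethylsilyloxy)pentanal
Conditions: (COCl)2, DMSO, CH2Cl2, −78 to −40 °C; Et3N
Reagents that add atoms: none
Why: Under Swern conditions a primary triethylsilyl ether is cleaved by the chlorosulfonium salt and oxidised in situ to the aldehyde, while the secondary TBS and tertiary triethylsilyl ethers are inert.

Step 13
Reactants: 17 aldehyde; 18 methyl acrylate
Product: 19 methyl (4R,6R)-4-(tert-butyldimethylsilyloxy)-3-hydroxy-6-[(2S,3S)-3-{[(4-methoxybenzyl)oxy]methyl}oxiran-2-yl]-2-methylidene-6-(triethylsilyloxy)heptanoate (both C3 epimers)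
Conditions: quinuclidine (0.5 equiv), MeOH (1 equiv), neat 18, 0 °C to rt
Reagents that add atoms: none
Why: Morita–Baylis–Hillman reaction of the aldehyde with the acrylate; the new carbinol (C7) forms as both epimers, which is irrelevant because step 14 makes this carbon trigonal.

Step 14
Reactants: 19 Morita–Baylis–Hillman adduct
Product: 20 methyl (2Z,4R,6R)-2-(bromomethyl)-4-(tert-butyldimethylsilyloxy)-6-[(2S,3S)-3-{[(4-methoxybenzyl)oxy]methyl}oxiran-2-yl]-6-(triethylsilyloxy)hept-2-enoate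
Conditions: N-bromosuccinimide, Me2S, CH2Cl2, −20 to 0 °C
Reagents that add atoms: N-bromosuccinimide, O=C1CCC(=O)N1Br
Why: The bromodimethylsulfonium reagent activates the allylic alcohol and bromide enters with allylic transposition (SN2') to give the conjugated (Z)-2-(bromomethyl)enoate.

Step 15
Reactants: 20 allylic bromide; 4 (Z)-3-iodobut-2-enal
Product: 22 (4S,5R)-4-{(1R,3R)-1-(tert-butyldimethylsilyloxy)-3-[(2S,3S)-3-{[(4-methoxybenzyl)oxy]methyl}oxiran-2-yl]-3-(triethylsilyloxy)butyl}-5-[(Z)-2-iodoprop-1-en-1-yl]-3-methylidenedihydrofuran-2(3H)-one, via hydroxy ester 21 (not isolated)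
Conditions: In powder, THF/H2O (3:1), rt; then pyridinium p-toluenesulfonate (cat.), CH2Cl2, rt
Reagents that add atoms: none
Why: Barbier allylation in which the (Z)-γ-substituted allylindium adds through its γ-carbon by a chair transition state (syn adduct, hence the cis-lactone), the C8 centre (C–H in the alkene plane to avoid A(1,3) strain, aldehyde anti to the C9 chain) fixing C7 and thereby C6, followed by lactonisation of the γ-hydroxy ester.

Step 16
Reactants: 22 lactone PMB ether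
Product: 23 (4S,5R)-4-{(1R,3R)-1-(tert-butyldimethylsilyloxy)-3-[(2S,3S)-3-(hydroxymethyl)oxiran-2-yl]-3-(triethylsilyloxy)butyl}-5-[(Z)-2-iodoprop-1-en-1-yl]-3-methylidenedihydrofuran-2(3H)-one
Conditions: DDQ, CH2Cl2/pH 7 buffer, 0 °C
Reagents that add atoms: none
Why: Oxidative cleavage of the PMB ether (electron transfer to DDQ, hydrolysis of the oxocarbenium ion) frees the C3 hydroxyl without touching the silyl ethers, the alkenyl iodide or the lactone.

Step 17
Reactants: 23 epoxy alcohol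
Product: 24 (2R,3S)-3-{(2R,4R)-4-(tert-butyldimethylsilyloxy)-4-[(2R,3S)-2-[(Z)-2-iodoprop-1-en-1-yl]-4-methylidene-5-oxotetrahydrofuran-3-yl]-2-(triethylsilyloxy)butan-2-yl}oxirane-2-carboxylic acid
Conditions: TEMPO (cat.), PhI(OAc)2, MeCN/pH 7 buffer, rt
Reagents that add atoms: water, O
Why: TEMPO/PhI(OAc)2 oxidation of the primary epoxy alcohol to the acid, as in step 6, tolerates the alkenyl iodide, the α-methylene lactone and the silyl ethers.

Step 18
Reactants: 24 seco-acid
Product: 26 (1S,2R,6S,7S,8R,10R)-8-(tert-butyldimethylsilyloxy)-1,2-epoxy-3-oxo-10-(triethylsilyloxy)germacra-4Z,11(13)-dien-12,6-olide, via S-pyridin-2-yl thioester 25 (not isolated)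
Conditions: 2,2'-dipyridyl disulfide, PPh3, THF, rt; then syringe-pump addition (12 h) to NiBr2(MeOCH2CH2OMe) (30 mol %), 4,4'-di-tert-butyl-2,2'-bipyridine (35 mol %), Zn dust, DMA, 25 °C, final 2 mM
Reagents that add atoms: none
Why: Proposed new method: an intramolecular nickel-catalysed reductive acyl–alkenyl cross-electrophile coupling, in which zerovalent nickel adds to the (Z)-C–I bond with retention, Zn reduces the alkenylnickel to the monovalent stage, this inserts into the C(acyl)–S bond of the tethered thioester, and reductive elimination forges C3–C4 and the ten-membered ring at the enone oxidation level (the cis-lactone and cis-oxirane act as turn elements and high dilution suppresses dimers); the closest known reaction type is the nickel-catalysed reductive ketone synthesis from alkyl iodides and 2-pyridyl thioesters, including its macrocyclic ketone-forming variant, which has not been shown for alkenyl iodides, α,β-epoxy thioesters or medium rings.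

Step 19
Reactants: 26 bis-silyl macrocycle
Product: 27 (1S,2R,6S,7R,8R,10R)-1,2-epoxy-8,10-dihydroxy-3-oxogermacra-4Z,11(13)-dien-12,6-olide
Conditions: HF·pyridine, pyridine, THF, 0 °C to rt
Reagents that add atoms: none
Why: Fluoride cleaves both Si–O bonds (strong Si–F bond) under pyridine-buffered conditions that spare the epoxy enone and the α-methylene lactone.

Step 20
Reactants: 28 angelic acid [(Z)-2-methylbut-2-enoic acid]
Product: 29 (Z)-2-methylbut-2-enoic 2,4,6-trichlorobenzoic anhydride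
Conditions: 2,4,6-trichlorobenzoyl chloride, Et3N, toluene, rt; filtered and used as a solution
Reagents that add atoms: 2,4,6-trichlorobenzoyl chloride, O=C(Cl)c1c(Cl)cc(Cl)cc1Cl
Why: The carboxylate attacks the aroyl chloride to give the mixed anhydride whose aroyl carbonyl is shielded by two ortho chlorines (Yamaguchi activation).

Step 21
Reactants: 27 diol; 29 mixed anhydride
Product: 30 (1S,2R,6S,7R,8R,10R)-8-[(Z)-2-methylbut-2-enoyloxy]-1,2-epoxy-10-hydroxy-3-oxogermacra-4Z,11(13)-dien-12,6-olide (target)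
Conditions: 29 (4 equiv), toluene, 75 °C
Reagents that add atoms: none
Why: Yamaguchi-type esterification in which the secondary C8 hydroxyl attacks the unhindered angeloyl carbonyl while the tertiary C10 hydroxyl does not react, and the absence of a nucleophilic catalyst keeps the (Z)-alkene from isomerising to the tiglate.

## Compound list

1 | ethyl but-2-ynoate | CC#CC(=O)OCC | starting material
2 | ethyl (Z)-3-iodobut-2-enoate | C/C(I)=C/C(=O)OCC | intermediate
3 | (Z)-3-iodobut-2-en-1-ol | C/C(I)=C/CO | intermediate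
4 | (Z)-3-iodobut-2-enal | C/C(I)=C/C=O | intermediate
5 | (Z)-but-2-ene-1,4-diol | OC/C=C\CO | starting material
6 | (Z)-4-[(4-methoxybenzyl)oxy]but-2-en-1-ol | COc1ccc(COC/C=C\CO)cc1 | intermediate
7 | [(2R,3S)-3-{[(4-methoxybenzyl)oxy]methyl}oxiran-2-yl]methanol | COc1ccc(COC[C@@H]2O[C@@H]2CO)cc1 | intermediate
8 | (2S,3S)-3-{[(4-methoxybenzyl)oxy]methyl}oxirane-2-carboxylic acid | COc1ccc(COC[C@@H]2O[C@@H]2C(O)=O)cc1 | intermediate
9 | (S)-oxiran-2-ylmethanol [(S)-glycidol] | OC[C@H]1CO1 | starting material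
10 | (S)-3-iodopropane-1,2-diol | OC[C@H](O)CI | intermediate
11 | (S)-1-iodo-3-(triethylsilyloxy)propan-2-ol | CC[Si](CC)(CC)OC[C@H](O)CI | intermediate
12 | (S)-2-(tert-butyldimethylsilyloxy)-1-iodo-3-(triethylsilyloxy)propane | CC[Si](CC)(CC)OC[C@H](O[Si](C)(C)C(C)(C)C)CI | intermediate
13 | S-pyridin-2-yl (2S,3S)-3-{[(4-methoxybenzyl)oxy]methyl}oxirane-2-carbothioate | COc1ccc(COC[C@@H]2O[C@@H]2C(=O)Sc2ccccn2)cc1 | intermediate
14 | (R)-3-(tert-butyldimethylsilyloxy)-1-[(2S,3S)-3-{[(4-methoxybenzyl)oxy]methyl}oxiran-2-yl]-4-(triethylsilyloxy)butan-1-one | CC[Si](CC)(CC)OC[C@H](O[Si](C)(C)C(C)(C)C)CC(=O)[C@H]1O[C@H]1COCc1ccc(OC)cc1 | intermediate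
15 | bromomagnesium (2R,4R)-4-(tert-butyldimethylsilyloxy)-2-[(2S,3S)-3-{[(4-methoxybenzyl)oxy]methyl}oxiran-2-yl]-5-(triethylsilyloxy)pentan-2-olate | CC[Si](CC)(CC)OC[C@H](O[Si](C)(C)C(C)(C)C)C[C@@](C)(O[Mg]Br)[C@H]1O[C@H]1COCc1ccc(OC)cc1 | intermediate
16 | (2R,4R)-4-(tert-butyldimethylsilyloxy)-2-[(2S,3S)-3-{[(4-methoxybenzyl)oxy]methyl}oxiran-2-yl]-2,5-bis(triethylsilyloxy)pentane | CC[Si](CC)(CC)OC[C@H](O[Si](C)(C)C(C)(C)C)C[C@@](C)(O[Si](CC)(CC)CC)[C@H]1O[C@H]1COCc1ccc(OC)cc1 | intermediate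
17 | (2R,4R)-2-(tert-butyldimethylsilyloxy)-4-[(2S,3S)-3-{[(4-methoxybenzyl)oxy]methyl}oxiran-2-yl]-4-(triethylsilyloxy)pentanal | O=C[C@H](O[Si](C)(C)C(C)(C)C)C[C@@](C)(O[Si](CC)(CC)CC)[C@H]1O[C@H]1COCc1ccc(OC)cc1 | intermediate
18 | methyl acrylate | C=CC(=O)OC | starting material
19 | methyl (4R,6R)-4-(tert-butyldimethylsilyloxy)-3-hydroxy-6-[(2S,3S)-3-{[(4-methoxybenzyl)oxy]methyl}oxiran-2-yl]-2-methylidene-6-(triethylsilyloxy)heptanoate (both C3 epimers) | C=C(C(=O)OC)C(O)[C@H](O[Si](C)(C)C(C)(C)C)C[C@@](C)(O[Si](CC)(CC)CC)[C@H]1O[C@H]1COCc1ccc(OC)cc1 | intermediate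
20 | methyl (2Z,4R,6R)-2-(bromomethyl)-4-(tert-butyldimethylsilyloxy)-6-[(2S,3S)-3-{[(4-methoxybenzyl)oxy]methyl}oxiran-2-yl]-6-(triethylsilyloxy)hept-2-enoate | COC(=O)/C(CBr)=C/[C@H](O[Si](C)(C)C(C)(C)C)C[C@@](C)(O[Si](CC)(CC)CC)[C@H]1O[C@H]1COCc1ccc(OC)cc1 | intermediate
21 | methyl (3S,4R,6R)-4-(tert-butyldimethylsilyloxy)-3-[(1R,2Z)-1-hydroxy-3-iodobut-2-en-1-yl]-6-[(2S,3S)-3-{[(4-methoxybenzyl)oxy]methyl}oxiran-2-yl]-2-methylidene-6-(triethylsilyloxy)heptanoate | COC(=O)C(=C)[C@@H]([C@@H](O)/C=C(/C)I)[C@H](O[Si](C)(C)C(C)(C)C)C[C@@](C)(O[Si](CC)(CC)CC)[C@H]1O[C@H]1COCc1ccc(OC)cc1 | intermediate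
22 | (4S,5R)-4-{(1R,3R)-1-(tert-butyldimethylsilyloxy)-3-[(2S,3S)-3-{[(4-methoxybenzyl)oxy]methyl}oxiran-2-yl]-3-(triethylsilyloxy)butyl}-5-[(Z)-2-iodoprop-1-en-1-yl]-3-methylidenedihydrofuran-2(3H)-one | C=C1C(=O)O[C@@H](/C=C(/C)I)[C@H]1[C@H](O[Si](C)(C)C(C)(C)C)C[C@@](C)(O[Si](CC)(CC)CC)[C@H]1O[C@H]1COCc1ccc(OC)cc1 | intermediate
23 | (4S,5R)-4-{(1R,3R)-1-(tert-butyldimethylsilyloxy)-3-[(2S,3S)-3-(hydroxymethyl)oxiran-2-yl]-3-(triethylsilyloxy)butyl}-5-[(Z)-2-iodoprop-1-en-1-yl]-3-methylidenedihydrofuran-2(3H)-one | C=C1C(=O)O[C@@H](/C=C(/C)I)[C@H]1[C@H](O[Si](C)(C)C(C)(C)C)C[C@@](C)(O[Si](CC)(CC)CC)[C@H]1O[C@H]1CO | intermediate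
24 | (2R,3S)-3-{(2R,4R)-4-(tert-butyldimethylsilyloxy)-4-[(2R,3S)-2-[(Z)-2-iodoprop-1-en-1-yl]-4-methylidene-5-oxotetrahydrofuran-3-yl]-2-(triethylsilyloxy)butan-2-yl}oxirane-2-carboxylic acid | C=C1C(=O)O[C@@H](/C=C(/C)I)[C@H]1[C@H](O[Si](C)(C)C(C)(C)C)C[C@@](C)(O[Si](CC)(CC)CC)[C@H]1O[C@H]1C(O)=O | intermediate
25 | S-pyridin-2-yl (2R,3S)-3-{(2R,4R)-4-(tert-butyldimethylsilyloxy)-4-[(2R,3S)-2-[(Z)-2-iodoprop-1-en-1-yl]-4-methylidene-5-oxotetrahydrofuran-3-yl]-2-(triethylsilyloxy)butan-2-yl}oxirane-2-carbothioate | C=C1C(=O)O[C@@H](/C=C(/C)I)[C@H]1[C@H](O[Si](C)(C)C(C)(C)C)C[C@@](C)(O[Si](CC)(CC)CC)[C@H]1O[C@H]1C(=O)Sc1ccccn1 | intermediate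
26 | (1S,2R,6S,7S,8R,10R)-8-(tert-butyldimethylsilyloxy)-1,2-epoxy-3-oxo-10-(triethylsilyloxy)germacra-4Z,11(13)-dien-12,6-olide | C=C1C(=O)O[C@H]2/C=C(/C)C(=O)[C@@H]3O[C@@H]3[C@](C)(O[Si](CC)(CC)CC)C[C@@H](O[Si](C)(C)C(C)(C)C)[C@@H]12 | intermediate
27 | (1S,2R,6S,7R,8R,10R)-1,2-epoxy-8,10-dihydroxy-3-oxogermacra-4Z,11(13)-dien-12,6-olide | C=C1C(=O)O[C@H]2/C=C(/C)C(=O)[C@@H]3O[C@@H]3[C@](C)(O)C[C@@H](O)[C@@H]12 | intermediate
28 | angelic acid [(Z)-2-methylbut-2-enoic acid] | C/C=C(/C)C(O)=O | starting material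
29 | (Z)-2-methylbut-2-enoic 2,4,6-trichlorobenzoic anhydride | C/C=C(/C)C(=O)OC(=O)c1c(Cl)cc(Cl)cc1Cl | intermediate
30 | (1S,2R,6S,7R,8R,10R)-8-[(Z)-2-methylbut-2-enoyloxy]-1,2-epoxy-10-hydroxy-3-oxogermacra-4Z,11(13)-dien-12,6-olide (CNP0383091.4) | C=C1C(=O)O[C@H]2/C=C(/C)C(=O)[C@@H]3O[C@@H]3[C@](C)(O)C[C@@H](OC(=O)/C(C)=C\C)[C@@H]12 | target

## Step count and risks

Total step count: 21.
Longest linear sequence: 14 steps (steps 4–6, then 10–19 and 21; the line through steps 7–9 is equally long).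

Steps most likely to fail:

Step 10 (nickel acyl–alkyl union; risk of reductive oxirane opening or radical side reactions). The fallback sets out from 8 and 12 and comes back at 14. Acid 8 is esterified with ethanethiol (N,N'-dicyclohexylcarbodiimide, DMAP cat., CH2Cl2) to the S-ethyl thioester F1. Iodide 12 is treated with Zn dust and LiCl in THF to give the alkylzinc iodide F2. Fukuyama coupling of F1 with F2 (PdCl2(PPh3)2 cat., toluene/THF, rt) runs through two-electron transmetalation, with no free alkyl radical and no excess reductant, and gives ketone 14.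

Step 15 (Barbier allylation; the facial selectivity rests on substrate control by C8 and may be modest). The fallback sets out from 19 and comes back at 22. Adduct 19 is acetylated (Ac2O, pyridine) to the allylic acetate F3. Borylation with bis(pinacolato)diboron catalysed by Pd2(dibenzylideneacetone)3 gives, with allylic transposition, the (E)-2-(borylmethyl)enoate F4. Allylboration of aldehyde 4 with F4 under the chiral phosphoric acid (R)-TRIP (toluene, 0 °C) passes through a closed chair transition state in which the catalyst, not the substrate, selects the aldehyde face. It gives hydroxy ester 21, which lactonises to 22.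

Step 18 (the proposed nickel macrocyclisation; risk of dimers, reduction of the alkenyl iodide, decarbonylation or oxirane opening). The fallback uses known chemistry, sets out from 23 and comes back at 26. Alcohol 23 is oxidised with Dess–Martin periodinane to the epoxy aldehyde F5. An intramolecular Nozaki–Hiyama–Kishi reaction (CrCl2, NiCl2 cat., DMSO/THF, high dilution) closes the ten-membered ring to the allylic alcohol F6 as a mixture of C3 epimers. A second Dess–Martin oxidation converges both epimers on enone 26.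

## Further compounds

F1 | step 10 | S-ethyl (2S,3S)-3-{[(4-methoxybenzyl)oxy]methyl}oxirane-2-carbothioate | CCSC(=O)[C@H]1O[C@H]1COCc1ccc(OC)cc1
F2 | step 10 | [(S)-2-(tert-butyldimethylsilyloxy)-3-(triethylsilyloxy)propyl]zinc iodide | I[Zn]C[C@@H](O[Si](C)(C)C(C)(C)C)CO[Si](CC)(CC)CC
F3 | step 15 | methyl (4R,6R)-3-acetoxy-4-(tert-butyldimethylsilyloxy)-6-[(2S,3S)-3-{[(4-methoxybenzyl)oxy]methyl}oxiran-2-yl]-2-methylidene-6-(triethylsilyloxy)heptanoate (both C3 epimers) | C=C(C(=O)OC)C(OC(C)=O)[C@H](O[Si](C)(C)C(C)(C)C)C[C@@](C)(O[Si](CC)(CC)CC)[C@H]1O[C@H]1COCc1ccc(OC)cc1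
F4 | step 15 | methyl (2E,4R,6R)-4-(tert-butyldimethylsilyloxy)-6-[(2S,3S)-3-{[(4-methoxybenzyl)oxy]methyl}oxiran-2-yl]-2-[(4,4,5,5-tetramethyl-1,3,2-dioxaborolan-2-yl)methyl]-6-(triethylsilyloxy)hept-2-enoate | COC(=O)/C(CB1OC(C)(C)C(C)(C)O1)=C/[C@H](O[Si](C)(C)C(C)(C)C)C[C@@](C)(O[Si](CC)(CC)CC)[C@H]1O[C@H]1COCc1ccc(OC)cc1
F5 | step 18 | (2R,3S)-3-{(2R,4R)-4-(tert-butyldimethylsilyloxy)-4-[(2R,3S)-2-[(Z)-2-iodoprop-1-en-1-yl]-4-methylidene-5-oxotetrahydrofuran-3-yl]-2-(triethylsilyloxy)butan-2-yl}oxirane-2-carbaldehyde | C=C1C(=O)O[C@@H](/C=C(/C)I)[C@H]1[C@H](O[Si](C)(C)C(C)(C)C)C[C@@](C)(O[Si](CC)(CC)CC)[C@H]1O[C@H]1C=O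
F6 | step 18 | 3-hydroxy analogue of 26: 8-(tert-butyldimethylsilyloxy)-1,2-epoxy-3-hydroxy-10-(triethylsilyloxy)germacra-4Z,11(13)-dien-12,6-olide (both C3 epimers; other centres as in 26) | C=C1C(=O)O[C@H]2/C=C(/C)C(O)[C@@H]3O[C@@H]3[C@](C)(O[Si](CC)(CC)CC)C[C@@H](O[Si](C)(C)C(C)(C)C)[C@@H]12
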